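**Strategy.** The route rests on disconnecting the bond between the benzene ring and the internal alkene carbon C2 of the hepta-1,5-dienyl chain. The key step forges it by copper-catalysed, alkoxide-directed anti-arylmagnesiation of a terminal alkyne. The oxygen on C3, the stereocentre next to C2 that later carries the angelate, chelates magnesium and steers the aryl group to C2. An aryl Grignard reagent and (S)-6-methylhept-5-en-1-yn-3-ol should thus give the 2-aryl allylic alcohol in one operation, with the 1,1-disubstituted alkene formed and the (S) configuration untouched. The hydroquinone ring travels as its trimethyl ether and is unmasked last through the p-quinone (CAN, then dithionite), which leaves the 3-methoxy group in place.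

Key step: step 7

Remark: chain atoms are numbered as in hepta-1,5-diene (C1 = CH2, C2 = aryl-bearing alkene carbon, C3 = stereocentre, S); the ester is the angelate, (Z)-2-methylbut-2-enoate.

Step 1
Reactants: 1 2,4-dimethoxy-3-methylbenzaldehyde
Product: 3 2,4-dimethoxy-3-methylphenol, via 2,4-dimethoxy-3-methylphenyl formate 2 (not isolated)
Conditions: mCPBA, CH2Cl2, 0 °C → rt; then K2CO3 (cat.), MeOH, rt
Reagents that add atoms: mCPBA (3-chloroperoxybenzoic acid), O=C(OO)c1cccc(Cl)c1
Why: Baeyer–Villiger (Dakin-type) oxidation, in which the electron-rich aryl group migrates in preference to hydrogen to give the formate, which is then methanolysed to the phenol.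

Step 2
Reactants: 3 2,4-dimethoxy-3-methylphenol
Product: 4 6-bromo-2,4-dimethoxy-3-methylphenol
Conditions: NBS (1.0 equiv), i-Pr2NH (0.1 equiv), CH2Cl2, −40 → 0 °C
Reagents that add atoms: N-bromosuccinimide, O=C1CCC(=O)N1Br
Why: Amine-mediated ortho-selective electrophilic bromination of a phenol, which should deliver bromine to C6, the only free position ortho to the hydroxyl (the para position is blocked by OMe and the other free CH is meta to the phenolic oxygen).

Step 3
Reactants: 4 6-bromo-2,4-dimethoxy-3-methylphenol
Product: 5 1-bromo-2,3,5-trimethoxy-4-methylbenzene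
Conditions: MeI, K2CO3, acetone, reflux
Reagents that add atoms: iodomethane, CI
Why: Williamson ether synthesis, which turns the phenol into a methyl ether that tolerates Grignard formation and is later removed oxidatively.

Step 4
Reactants: 6 4-methylpent-3-enoic acid
Product: 8 N-methoxy-N,4-dimethylpent-3-enamide, via 1-(1H-imidazol-1-yl)-4-methylpent-3-en-1-one 7 (not isolated)
Conditions: CDI, CH2Cl2, 0 °C → rt; then MeNH(OMe)·HCl, rt
Reagents that add atoms: 1,1'-carbonyldiimidazole, O=C(n1ccnc1)n1ccnc1 (imidazolyl group of 7 only); N,O-dimethylhydroxylamine hydrochloride, CNOC.Cl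
Why: CDI-mediated Weinreb amide formation through the acyl imidazolide, under near-neutral conditions that should leave the β,γ-alkene in place.

Step 5
Reactants: 8 N-methoxy-N,4-dimethylpent-3-enamide; 9 ethynyltrimethylsilane
Product: 11 6-methyl-1-(trimethylsilyl)hept-5-en-1-yn-3-one, via lithium (trimethylsilyl)acetylide 10 (not isolated)
Conditions: 9, n-BuLi, THF, −78 °C; then 8, −78 → −20 °C; cold sat. aq. NH4Cl
Reagents that add atoms: n-butyllithium, [Li]CCCC (lithium of 10 only)
Why: Weinreb ketone synthesis, in which the chelated tetrahedral adduct prevents over-addition, while the weakly basic acetylide and the cold quench should keep the β,γ-unsaturated ynone from moving into conjugation.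

Step 6
Reactants: 11 6-methyl-1-(trimethylsilyl)hept-5-en-1-yn-3-one
Product: 13 (S)-6-methylhept-5-en-1-yn-3-ol, via (S)-6-methyl-1-(trimethylsilyl)hept-5-en-1-yn-3-ol 12 (not isolated)
Conditions: Ru[(S,S)-TsDPEN](p-cymene) (1 mol %), i-PrOH, rt; evaporate; then K2CO3 (cat.), MeOH, rt
Reagents that add atoms: none
Why: Noyori asymmetric transfer hydrogenation of an ynone, in which the (S,S)-catalyst should deliver hydride to the face that gives the (S)-propargylic alcohol (the alkynyl group takes the place of the aryl group of acetophenone in the six-membered transition state), followed by base-catalysed methanolysis of the C–Si bond.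

Step 7
Reactants: 5 1-bromo-2,3,5-trimethoxy-4-methylbenzene; 13 (S)-6-methylhept-5-en-1-yn-3-ol
Product: 16 (S)-6-methyl-2-(2,3,5-trimethoxy-4-methylphenyl)hepta-1,5-dien-3-ol, via (2,3,5-trimethoxy-4-methylphenyl)magnesium bromide 14 (not isolated), via cyclic alkenylmagnesium alkoxide 15 (not isolated)
Conditions: 5 (2.5 equiv), Mg, THF, 50 °C; then 13, CuI (15 mol %), Et2O/THF, 0 → 40 °C; sat. aq. NH4Cl
Reagents that add atoms: magnesium, [Mg] (retained only in 14 and 15)
Why: The first equivalent of 14 turns 13 into its magnesium alkoxide, and copper(I) then relays the aryl group from magnesium to the internal alkyne carbon C2 in an alkoxide-directed anti-carbometalation, which leaves magnesium on the terminal carbon, bound to the C3 oxygen in the five-membered chelate 15; aqueous NH4Cl protonates the C–Mg and O–Mg bonds to give the 1,1-disubstituted alkene. The closest known reaction type is the copper-catalysed anti-arylmagnesiation of propargylic alcohols to 2-aryl allylic alcohols. The only ring closed is the temporary O–Mg–C chelate of 15 (five-membered, closed by capture of the alkenyl–magnesium bond by the alkoxide, formally 5-endo with respect to the alkyne), and the work-up opens it again, so no ring of the product is formed. No new stereocentre arises: C3 keeps the S configuration set in step 6 because none of its bonds is broken and a magnesium alkoxide has no epimerisation pathway. The step needs regioselectivity for aryl delivery to C2 over C1, which chelation by the C3 alkoxide secures, and chemoselectivity for the alkyne over the trisubstituted C5=C6 alkene, which is secured because an unactivated alkene does not undergo carbometalation under these conditions.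

Step 8
Reactants: 16 (S)-6-methyl-2-(2,3,5-trimethoxy-4-methylphenyl)hepta-1,5-dien-3-ol; 17 angelic acid ((Z)-2-methylbut-2-enoic acid)
Product: 19 (S)-6-methyl-2-(2,3,5-trimethoxy-4-methylphenyl)hepta-1,5-dien-3-yl (Z)-2-methylbut-2-enoate, via angelic 2,4,6-trichlorobenzoic anhydride 18 (not isolated)
Conditions: 17, 2,4,6-trichlorobenzoyl chloride, Et3N, toluene, rt; then 16, 80 °C (no DMAP)
Reagents that add atoms: 2,4,6-trichlorobenzoyl chloride, O=C(Cl)c1c(Cl)cc(Cl)cc1Cl (aroyl group of 18 only)
Why: Yamaguchi-type mixed-anhydride esterification, in which the alcohol attacks the less hindered angeloyl carbonyl and the absence of a nucleophilic catalyst should keep the Z-enoate from isomerising to the tiglate, while the C3–O bond and its configuration are untouched.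

Step 9
Reactants: 19 (S)-6-methyl-2-(2,3,5-trimethoxy-4-methylphenyl)hepta-1,5-dien-3-yl (Z)-2-methylbut-2-enoate
Product: 21 (S)-2-(2,5-dihydroxy-3-methoxy-4-methylphenyl)-6-methylhepta-1,5-dien-3-yl (Z)-2-methylbut-2-enoate, via p-quinone angelate 20 (not isolated)
Conditions: CAN (2.5 equiv), MeCN/H2O, 0 °C, short reaction time; then excess aq. Na2S2O4, EtOAc, rt, under Ar
Reagents that add atoms: water, O
Why: Ceric ammonium nitrate oxidative demethylation of the para-disposed 2- and 5-methoxy groups (arene radical cation, ipso attack of water, loss of methanol) should give the p-quinone with the 3-methoxy group retained as a vinylogous ester, and dithionite reduction of the quinone then gives the hydroquinone without touching the ester or the alkenes.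

**Compound list**

1 | 2,4-dimethoxy-3-methylbenzaldehyde | O=Cc1ccc(OC)c(C)c1OC | starting material
2 | 2,4-dimethoxy-3-methylphenyl formate | O=COc1ccc(OC)c(C)c1OC | intermediate
3 | 2,4-dimethoxy-3-methylphenol | Oc1ccc(OC)c(C)c1OC | intermediate
4 | 6-bromo-2,4-dimethoxy-3-methylphenol | Oc1c(Br)cc(OC)c(C)c1OC | intermediate
5 | 1-bromo-2,3,5-trimethoxy-4-methylbenzene | COc1c(Br)cc(OC)c(C)c1OC | intermediate
6 | 4-methylpent-3-enoic acid | CC(C)=CCC(=O)O | starting material
7 | 1-(1H-imidazol-1-yl)-4-methylpent-3-en-1-one | CC(C)=CCC(=O)n1ccnc1 | intermediate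
8 | N-methoxy-N,4-dimethylpent-3-enamide | CC(C)=CCC(=O)N(C)OC | intermediate
9 | ethynyltrimethylsilane | C#C[Si](C)(C)C | starting material
10 | lithium (trimethylsilyl)acetylide | [Li]C#C[Si](C)(C)C | intermediate
11 | 6-methyl-1-(trimethylsilyl)hept-5-en-1-yn-3-one | CC(C)=CCC(=O)C#C[Si](C)(C)C | intermediate
12 | (S)-6-methyl-1-(trimethylsilyl)hept-5-en-1-yn-3-ol | C[Si](C)(C)C#C[C@H](CC=C(C)C)O | intermediate
13 | (S)-6-methylhept-5-en-1-yn-3-ol | C#C[C@H](CC=C(C)C)O | intermediate
14 | (2,3,5-trimethoxy-4-methylphenyl)magnesium bromide | COc1c([Mg]Br)cc(OC)c(C)c1OC | intermediate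
15 | cyclic alkenylmagnesium alkoxide: (S)-5-(3-methylbut-2-en-1-yl)-4-(2,3,5-trimethoxy-4-methylphenyl)-2,5-dihydro-1,2-oxamagnesole | CC(C)=CC[C@@H]1O[Mg]C=C1c1cc(OC)c(C)c(OC)c1OC | intermediate
16 | (S)-6-methyl-2-(2,3,5-trimethoxy-4-methylphenyl)hepta-1,5-dien-3-ol | C=C(c1cc(OC)c(C)c(OC)c1OC)[C@H](CC=C(C)C)O | intermediate
17 | angelic acid, (Z)-2-methylbut-2-enoic acid | C/C=C(/C)C(=O)O | starting material
18 | angelic 2,4,6-trichlorobenzoic anhydride | C/C=C(/C)C(=O)OC(=O)c1c(Cl)cc(Cl)cc1Cl | intermediate
19 | (S)-6-methyl-2-(2,3,5-trimethoxy-4-methylphenyl)hepta-1,5-dien-3-yl (Z)-2-methylbut-2-enoate | C=C(c1cc(OC)c(C)c(OC)c1OC)[C@H](CC=C(C)C)OC(=O)/C(C)=C\C | intermediate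
20 | (S)-2-(5-methoxy-4-methyl-3,6-dioxocyclohexa-1,4-dien-1-yl)-6-methylhepta-1,5-dien-3-yl (Z)-2-methylbut-2-enoate | C=C(C1=CC(=O)C(C)=C(OC)C1=O)[C@H](CC=C(C)C)OC(=O)/C(C)=C\C | intermediate
21 | (S)-2-(2,5-dihydroxy-3-methoxy-4-methylphenyl)-6-methylhepta-1,5-dien-3-yl (Z)-2-methylbut-2-enoate | C=C(c1cc(O)c(C)c(OC)c1O)[C@H](CC=C(C)C)OC(=O)/C(C)=C\C | target

**Step count and risks**

Total step count: 9. Longest linear sequence: 6 steps (steps 1, 2, 3, 7, 8, 9 or steps 4, 5, 6, 7, 8, 9).

Step 7 (key step). The hindered, electron-rich aryl Grignard reagent may add sluggishly, the terminal alkyne may be deprotonated instead of carbometalated, and much of the aryl reagent may be lost as the protonated arene. The fallback replaces the directed carbometalation by a regioselective borylation and cross-coupling. It sets out from 13: NHC–copper-catalysed α-selective protoboration (N-aryl imidazolinylidene–CuCl, NaOt-Bu, B2pin2, MeOH, THF, −50 → −15 °C) should give (S)-6-methyl-2-(4,4,5,5-tetramethyl-1,3,2-dioxaborolan-2-yl)hepta-1,5-dien-3-ol F1. Suzuki–Miyaura coupling of F1 with 5 (Pd(OAc)2/SPhos, K3PO4, THF/H2O, 40 °C) returns to the route at 16.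

Step 9. Over-oxidation of the electron-rich styrene unit, competing ortho-quinone formation from the adjacent 2,3-dimethoxy pair, or decomposition of the vinylquinone before reduction may erode the last step. The fallback avoids ceric ion by leaving the oxygen ortho to the side chain as a free phenol, so that the oxidation becomes a regiospecific hypervalent-iodine oxidation of a p-methoxyphenol. It sets out from 13 (through boronate F1, made as above) and from 4. Esterification of F1 with the mixed anhydride 18 (toluene, 80 °C) should give (S)-6-methyl-2-(4,4,5,5-tetramethyl-1,3,2-dioxaborolan-2-yl)hepta-1,5-dien-3-yl (Z)-2-methylbut-2-enoate F2. Suzuki–Miyaura coupling of F2 with bromophenol 4 (Pd(OAc)2/SPhos, K3PO4, THF/H2O, rt → 40 °C) should give (S)-2-(2-hydroxy-3,5-dimethoxy-4-methylphenyl)-6-methylhepta-1,5-dien-3-yl (Z)-2-methylbut-2-enoate F3. Oxidation of F3 with PhI(OAc)2 in MeCN/H2O at 0 °C returns to the route at 20, which is reduced with Na2S2O4 to 21 as in step 9.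

Step 2. Bromination may occur in part at C5 (ortho and para to the two methoxy groups), or twice, giving the wrong substitution pattern. The fallback replaces electrophilic substitution by directed ortho-metalation. It sets out from 3: MOMCl, i-Pr2NEt, CH2Cl2 should give 1,3-dimethoxy-4-(methoxymethoxy)-2-methylbenzene F4. Treatment with n-BuLi (THF, 0 °C) should lithiate only next to the MOM ether to give [3,5-dimethoxy-2-(methoxymethoxy)-4-methylphenyl]lithium F5. Quenching with 1,2-dibromoethane should give 1-bromo-3,5-dimethoxy-2-(methoxymethoxy)-4-methylbenzene F6. Cleavage of the MOM ether (HCl, MeOH, rt) returns to the route at 4.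

**Further compounds**

F1 | step 7 | (S)-6-methyl-2-(4,4,5,5-tetramethyl-1,3,2-dioxaborolan-2-yl)hepta-1,5-dien-3-ol | C=C(B1OC(C)(C)C(C)(C)O1)[C@H](CC=C(C)C)O
F2 | step 9 | (S)-6-methyl-2-(4,4,5,5-tetramethyl-1,3,2-dioxaborolan-2-yl)hepta-1,5-dien-3-yl (Z)-2-methylbut-2-enoate | C=C(B1OC(C)(C)C(C)(C)O1)[C@H](CC=C(C)C)OC(=O)/C(C)=C\C
F3 | step 9 | (S)-2-(2-hydroxy-3,5-dimethoxy-4-methylphenyl)-6-methylhepta-1,5-dien-3-yl (Z)-2-methylbut-2-enoate | C=C(c1cc(OC)c(C)c(OC)c1O)[C@H](CC=C(C)C)OC(=O)/C(C)=C\C
F4 | step 2 | 1,3-dimethoxy-4-(methoxymethoxy)-2-methylbenzene | COCOc1ccc(OC)c(C)c1OC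
F5 | step 2 | [3,5-dimethoxy-2-(methoxymethoxy)-4-methylphenyl]lithium | [Li]c1cc(OC)c(C)c(OC)c1OCOC
F6 | step 2 | 1-bromo-3,5-dimethoxy-2-(methoxymethoxy)-4-methylbenzene | COCOc1c(Br)cc(OC)c(C)c1OC
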